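**Retrosynthetic overview**
- The side-chain oxirane is made last, by catalyst-controlled epoxidation of a prenyl-type alkene. Before that, the three (Z)-2-methylbut-2-enoyl (angeloyl) esters are put on a ring-epoxy triol in one operation with a mixed anhydride prepared in its own branch.
- The ring trans-diol comes from hydroxyl-directed reduction of an α-hydroxy ketone, which comes from Rubottom oxidation of a silyl enol ether.
- Key disconnection: the bond between ring C4 and the 1,1-disubstituted alkene carbon, formed in a nickel-catalysed, branch-selective reductive coupling of a bicyclic epoxy enone, a terminal alkyne and a silane, which also delivers that silyl enol ether.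
- The epoxy enone is a masked methylcyclohexadienone made in four steps from a bought methylcyclohexenone; the carbocycle is bought, and its oxirane is the first ring formed.
- The alkyne is made in four steps from a C6 unsaturated acid and a silylacetylene (the carbinol centre by asymmetric transfer hydrogenation); the side-chain oxirane is the last ring formed.

Assumption: ring locants are those of 7-oxabicyclo[4.1.0]heptane (C1 bears the methyl group, C2 and C3 the ring esters, C4 the side chain), which makes the target the (1S,2S,3R,4R,6S) ring isomer with a (3S) side-chain ester carbon, a (2R) oxirane and three (Z)-esters.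

**Route**

Step 1
Reactants: 1 2-methylcyclohex-2-en-1-one
Product: 2 (R)-2-methylcyclohex-2-en-1-ol
Conditions: (S)-Me-CBS oxazaborolidine [(S)-1-methyl-3,3-diphenyltetrahydro-1H,3H-pyrrolo[1,2-c][1,3,2]oxazaborole] (10 mol%), BH3·SMe2 (0.6 equiv), THF, −20 °C; MeOH quench
Reagents that add atoms: none
Why: Corey–Bakshi–Shibata reduction, in which the (S)-oxazaborolidine binds the ketone with the substituted vinyl arm as the large group and delivers hydride to one carbonyl face, sets the (R)-carbinol (about 90–94% ee expected) that steers the next step.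

Step 2
Reactants: 2 (R)-2-methylcyclohex-2-en-1-ol
Product: 3 (1R,2R,6S)-1-methyl-7-oxabicyclo[4.1.0]heptan-2-ol
Conditions: VO(acac)2 (2 mol%), t-BuOOH (1.5 equiv), CH2Cl2, 0 to 25 °C
Reagents that add atoms: tert-butyl hydroperoxide, CC(C)(C)OO
Why: Hydroxyl-directed vanadium-catalysed epoxidation of a cyclic allylic alcohol delivers oxygen to the alkene face syn to the OH, which fixes the two oxirane centres C1 and C6 that relay all later ring stereochemistry.

Step 3
Reactants: 3 (1R,2R,6S)-1-methyl-7-oxabicyclo[4.1.0]heptan-2-ol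
Product: 4 (1S,6S)-1-methyl-7-oxabicyclo[4.1.0]heptan-2-one
Conditions: (n-Pr4N)RuO4 (5 mol%), N-methylmorpholine N-oxide (1.5 equiv), CH2Cl2, 25 °C
Reagents that add atoms: none
Why: Ley–Griffith oxidation of the secondary alcohol is neutral, leaves the oxirane intact and removes the carbinol centre that has done its directing work.

Step 4
Reactants: 4 (1S,6S)-1-methyl-7-oxabicyclo[4.1.0]heptan-2-one
Product: 5 (1S,6S)-1-methyl-7-oxabicyclo[4.1.0]hept-3-en-2-one
Conditions: LiN(i-Pr)2 (1.1 equiv), THF, −78 °C; then N-tert-butylbenzenesulfinimidoyl chloride (1.2 equiv), −78 °C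
Reagents that add atoms: none
Why: Mukaiyama dehydrogenation works here because only C3 can enolise (C1 is a quaternary oxirane carbon), so the lithium enolate is sulfenylated and syn-eliminates at low temperature to the C3=C4 enone without palladium or warm base that could open the oxirane.

Step 5
Reactants: 6 4-methylpent-3-enoic acid
Product: 7 N-methoxy-N,4-dimethylpent-3-enamide
Conditions: 1,1'-carbonyldiimidazole (1.1 equiv), CH2Cl2, 25 °C; then MeNH(OMe)·HCl (1.2 equiv)
Reagents that add atoms: N,O-dimethylhydroxylamine hydrochloride, CNOC.Cl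
Why: Aminolysis of the acyl imidazolide gives the Weinreb amide, which stops the following acetylide addition at the ketone stage.

Step 6
Reactants: 7 N-methoxy-N,4-dimethylpent-3-enamide; 8 ethynyltrimethylsilane
Product: 9 6-methyl-1-(trimethylsilyl)hept-5-en-1-yn-3-one
Conditions: 8, n-BuLi (1.2 equiv), THF, −78 °C; then 7, −78 to 0 °C; aq. NH4Cl
Reagents that add atoms: none
Why: Weinreb ketone synthesis, in which the lithium acetylide adds once to give a chelated tetrahedral intermediate that collapses to the ynone only on quench.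

Step 7
Reactants: 9 6-methyl-1-(trimethylsilyl)hept-5-en-1-yn-3-one
Product: 10 (S)-6-methyl-1-(trimethylsilyl)hept-5-en-1-yn-3-ol
Conditions: RuCl[(S,S)-TsDPEN](p-cymene) (1 mol%), i-PrOH, 25 °C
Reagents that add atoms: none
Why: Noyori asymmetric transfer hydrogenation, whose (S,S)-TsDPEN ruthenium hydride distinguishes the alkynyl from the alkyl flank of the ynone in an outer-sphere transition state, sets the (S)-carbinol (the future side-chain ester carbon, >95% ee expected) without touching alkene or alkyne.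

Step 8
Reactants: 10 (S)-6-methyl-1-(trimethylsilyl)hept-5-en-1-yn-3-ol
Product: 12 (S)-triethyl[(6-methylhept-5-en-1-yn-3-yl)oxy]silane, via bis-silyl ether 11 (not isolated)
Conditions: Et3SiCl (1.2 equiv), imidazole (2.4 equiv), CH2Cl2, 0 °C; silica plug; then K2CO3 (0.2 equiv), MeOH, 25 °C
Reagents that add atoms: chlorotriethylsilane, CC[Si](Cl)(CC)CC
Why: O-silylation followed by selective methanolysis of the much more labile alkynyl C–Si bond unmasks the terminal alkyne while the secondary triethylsilyl ether survives.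

Step 9
Reactants: 13 (Z)-2-methylbut-2-enoic acid (angelic acid)
Product: 14 (Z)-2-methylbut-2-enoic 2,4,6-trichlorobenzoic anhydride
Conditions: 2,4,6-Cl3C6H2COCl (1.0 equiv), Et3N (1.05 equiv), toluene, 25 °C; filtered and used as a toluene solution
Reagents that add atoms: 2,4,6-trichlorobenzoyl chloride, O=C(Cl)c1c(Cl)cc(Cl)cc1Cl
Why: Yamaguchi-type activation gives a mixed anhydride whose hindered trichlorobenzoyl carbonyl steers alcohols to the angeloyl carbonyl, and the (Z)-geometry is kept because no nucleophilic catalyst is present.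

Step 10
Reactants: 5 (1S,6S)-1-methyl-7-oxabicyclo[4.1.0]hept-3-en-2-one; 12 (S)-triethyl[(6-methylhept-5-en-1-yn-3-yl)oxy]silane
Product: 15 (1S,4S,6S)-1-methyl-4-[(3S)-6-methyl-3-(triethylsilyloxy)hepta-1,5-dien-2-yl]-2-(triethylsilyloxy)-7-oxabicyclo[4.1.0]hept-2-ene
Conditions: Ni(cod)2 (10 mol%), 1,3-bis[2,6-bis(1-phenylethyl)-4-methylphenyl]imidazolin-2-ylidene (10 mol%, free carbene, no added base; matched enantiomer, all four stereocentres alike), Et3SiH (2 equiv), toluene, 25 °C, slow addition of 12
Reagents that add atoms: triethylsilane, CC[SiH](CC)CC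
Why: Proposed new method: a branch-selective (Markovnikov) three-component reductive coupling of a terminal alkyne, a cyclic enone and a silane on zerovalent nickel carrying a very bulky chiral N-heterocyclic carbene, in which oxidative cyclisation of the nickel-bound enone and alkyne gives a nickelacycle where the large N-aryl groups keep the alkyne substituent away from nickel so that the C–C bond forms between the internal alkyne carbon and the enone β-carbon C4 on the face anti to the oxirane oxygen (the ligand antipode that reinforces this bias is used), after which Si–H σ-bond metathesis at the nickel enolate oxygen and C–H reductive elimination release the 1,1-disubstituted alkene and the triethylsilyl enol ether with every atom of 5, 12 and the silane retained, setting the C4 stereocentre; the closest known reactions are the nickel-catalysed enone–alkyne–silane reductive coupling to enol silanes (linear regiochemistry with terminal alkynes) and the large-carbene regiochemical reversal known for aldehyde–alkyne reductive couplings.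

Step 11
Reactants: 15 (1S,4S,6S)-1-methyl-4-[(3S)-6-methyl-3-(triethylsilyloxy)hepta-1,5-dien-2-yl]-2-(triethylsilyloxy)-7-oxabicyclo[4.1.0]hept-2-ene
Product: 17 (1S,3R,4R,6S)-3-hydroxy-4-[(3S)-3-hydroxy-6-methylhepta-1,5-dien-2-yl]-1-methyl-7-oxabicyclo[4.1.0]heptan-2-one, via silyloxy oxirane 16 (not isolated)
Conditions: dimethyldioxirane (1.05 equiv, acetone solution), CH2Cl2, −78 to −40 °C; then HF·pyridine, pyridine, THF, 0 °C
Reagents that add atoms: dimethyldioxirane, CC1(C)OO1
Why: Rubottom oxidation, in which the electron-rich enol silane is epoxidised much faster than the other alkenes and from the face anti to the C4 side chain and the C1 methyl group, puts the new C3 hydroxyl trans to the side chain, and buffered fluoride then opens the silyloxy oxirane and removes both silyl groups.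

Step 12
Reactants: 17 (1S,3R,4R,6S)-3-hydroxy-4-[(3S)-3-hydroxy-6-methylhepta-1,5-dien-2-yl]-1-methyl-7-oxabicyclo[4.1.0]heptan-2-one
Product: 18 (1R,2S,3R,4R,6S)-4-[(3S)-3-hydroxy-6-methylhepta-1,5-dien-2-yl]-1-methyl-7-oxabicyclo[4.1.0]heptane-2,3-diol
Conditions: Me4NBH(OAc)3 (4 equiv), MeCN/AcOH (2:1), −30 °C
Reagents that add atoms: none
Why: Hydroxyl-directed (Evans–Saksena) reduction, in which the borohydride bound to the C3 oxygen delivers hydride intramolecularly to the carbonyl face on the side of that oxygen, gives the C2 alcohol trans to the C3 hydroxyl and anti to the oxirane oxygen (the all-equatorial diol).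

Step 13
Reactants: 18 (1R,2S,3R,4R,6S)-4-[(3S)-3-hydroxy-6-methylhepta-1,5-dien-2-yl]-1-methyl-7-oxabicyclo[4.1.0]heptane-2,3-diol; 14 (Z)-2-methylbut-2-enoic 2,4,6-trichlorobenzoic anhydride
Product: 19 (1S,2S,3R,4R,6S)-1-methyl-4-[(3S)-6-methyl-3-{[(Z)-2-methylbut-2-enoyl]oxy}hepta-1,5-dien-2-yl]-7-oxabicyclo[4.1.0]heptane-2,3-diyl bis[(Z)-2-methylbut-2-enoate]
Conditions: 14 (6 equiv), Et3N (6 equiv), toluene, 75 °C, no DMAP
Reagents that add atoms: none
Why: Yamaguchi esterification without a nucleophilic catalyst acylates all three secondary hydroxyls at the angeloyl carbonyl with retention of the (Z)-geometry and of every carbinol configuration, while the amine buffers the liberated acid away from the oxirane.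

Step 14
Reactants: 19 (1S,2S,3R,4R,6S)-1-methyl-4-[(3S)-6-methyl-3-{[(Z)-2-methylbut-2-enoyl]oxy}hepta-1,5-dien-2-yl]-7-oxabicyclo[4.1.0]heptane-2,3-diyl bis[(Z)-2-methylbut-2-enoate]
Product: 20 (1S,2S,3R,4R,6S)-4-{(3S)-4-[(2R)-3,3-dimethyloxiran-2-yl]-3-{[(Z)-2-methylbut-2-enoyl]oxy}but-1-en-2-yl}-1-methyl-7-oxabicyclo[4.1.0]heptane-2,3-diyl bis[(Z)-2-methylbut-2-enoate] (CNP0258231.1)
Conditions: Shi ketone from D-fructose [1,2:4,5-di-O-isopropylidene-β-D-erythro-2,3-hexodiulo-2,6-pyranose] (30 mol%), Oxone (2KHSO5·KHSO4·K2SO4), K2CO3, Bu4NHSO4 (cat.), MeCN/CH2(OMe)2/aq. Na2B4O7 buffer (pH 10.5), 0 °C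
Reagents that add atoms: potassium peroxymonosulfate (active salt of Oxone), [K+].[O-]S(=O)(=O)OO
Why: Shi asymmetric epoxidation, in which the chiral dioxirane attacks the only electron-rich trisubstituted alkene through a spiro transition state from the face that gives the (R)-oxirane, leaves the hindered 1,1-disubstituted alkene and the electron-poor angelates untouched.

**Compound list**
1 | 2-methylcyclohex-2-en-1-one | CC1=CCCCC1=O | starting material
2 | (R)-2-methylcyclohex-2-en-1-ol | CC1=CCCC[C@H]1O | intermediate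
3 | (1R,2R,6S)-1-methyl-7-oxabicyclo[4.1.0]heptan-2-ol | C1C[C@@H]2O[C@]2(C)[C@H](O)C1 | intermediate
4 | (1S,6S)-1-methyl-7-oxabicyclo[4.1.0]heptan-2-one | C1C[C@@H]2O[C@]2(C)C(=O)C1 | intermediate
5 | (1S,6S)-1-methyl-7-oxabicyclo[4.1.0]hept-3-en-2-one | C1[C@@H]2O[C@]2(C)C(=O)C=C1 | intermediate
6 | 4-methylpent-3-enoic acid | CC(C)=CCC(=O)O | starting material
7 | N-methoxy-N,4-dimethylpent-3-enamide | CC(C)=CCC(=O)N(C)OC | intermediate
8 | ethynyltrimethylsilane | C#C[Si](C)(C)C | starting material
9 | 6-methyl-1-(trimethylsilyl)hept-5-en-1-yn-3-one | CC(C)=CCC(=O)C#C[Si](C)(C)C | intermediate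
10 | (S)-6-methyl-1-(trimethylsilyl)hept-5-en-1-yn-3-ol | C[Si](C)(C)C#C[C@H](CC=C(C)C)O | intermediate
11 | (S)-triethyl{[6-methyl-1-(trimethylsilyl)hept-5-en-1-yn-3-yl]oxy}silane (bis-silyl ether) | C[Si](C)(C)C#C[C@H](CC=C(C)C)O[Si](CC)(CC)CC | intermediate
12 | (S)-triethyl[(6-methylhept-5-en-1-yn-3-yl)oxy]silane | C#C[C@H](CC=C(C)C)O[Si](CC)(CC)CC | intermediate
13 | (Z)-2-methylbut-2-enoic acid (angelic acid) | C/C=C(/C)C(=O)O | starting material
14 | (Z)-2-methylbut-2-enoic 2,4,6-trichlorobenzoic anhydride | C/C=C(/C)C(=O)OC(=O)c1c(Cl)cc(Cl)cc1Cl | intermediate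
15 | (1S,4S,6S)-1-methyl-4-[(3S)-6-methyl-3-(triethylsilyloxy)hepta-1,5-dien-2-yl]-2-(triethylsilyloxy)-7-oxabicyclo[4.1.0]hept-2-ene | C=C([C@H](CC=C(C)C)O[Si](CC)(CC)CC)[C@H]1C[C@@H]2O[C@]2(C)C(O[Si](CC)(CC)CC)=C1 | intermediate
16 | silyloxy oxirane: the C2–C3 epoxide of 15 on the face of the existing oxirane (anti to the C4 side chain), C2 keeping its triethylsilyloxy group; 3,8-dioxatricyclo[5.1.0.0(2,4)]octane core | C=C([C@H](CC=C(C)C)O[Si](CC)(CC)CC)[C@H]1C[C@@H]2O[C@]2(C)[C@]3(O[Si](CC)(CC)CC)O[C@H]13 | intermediate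
17 | (1S,3R,4R,6S)-3-hydroxy-4-[(3S)-3-hydroxy-6-methylhepta-1,5-dien-2-yl]-1-methyl-7-oxabicyclo[4.1.0]heptan-2-one | C=C([C@H](CC=C(C)C)O)[C@H]1C[C@@H]2O[C@]2(C)C(=O)[C@@H]1O | intermediate
18 | (1R,2S,3R,4R,6S)-4-[(3S)-3-hydroxy-6-methylhepta-1,5-dien-2-yl]-1-methyl-7-oxabicyclo[4.1.0]heptane-2,3-diol | C=C([C@H](CC=C(C)C)O)[C@H]1C[C@@H]2O[C@]2(C)[C@@H](O)[C@@H]1O | intermediate
19 | (1S,2S,3R,4R,6S)-1-methyl-4-[(3S)-6-methyl-3-{[(Z)-2-methylbut-2-enoyl]oxy}hepta-1,5-dien-2-yl]-7-oxabicyclo[4.1.0]heptane-2,3-diyl bis[(Z)-2-methylbut-2-enoate] | C=C([C@H](CC=C(C)C)OC(=O)/C(C)=C\C)[C@H]1C[C@@H]2O[C@]2(C)[C@@H](OC(=O)/C(C)=C\C)[C@@H]1OC(=O)/C(C)=C\C | intermediate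
20 | (1S,2S,3R,4R,6S)-4-{(3S)-4-[(2R)-3,3-dimethyloxiran-2-yl]-3-{[(Z)-2-methylbut-2-enoyl]oxy}but-1-en-2-yl}-1-methyl-7-oxabicyclo[4.1.0]heptane-2,3-diyl bis[(Z)-2-methylbut-2-enoate] | C=C([C@H](C[C@H]1OC1(C)C)OC(=O)/C(C)=C\C)[C@H]1C[C@@H]2O[C@]2(C)[C@@H](OC(=O)/C(C)=C\C)[C@@H]1OC(=O)/C(C)=C\C | target

**Step count**
Total: 14 steps. Longest linear sequence: 9 steps (1–4 then 10–14; the branch 5–8 then 10–14 is equally long), which is 64% of the total. Step 9 is a one-step third branch.

**Steps most likely to fail, with fallbacks**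

Step 10, the proposed coupling. It can fail through linear regiochemistry, wrong facial selectivity, or reductive opening of the keto-oxirane by low-valent nickel. The fallback uses known chemistry, sets out from 12 (with 5 as partner) and comes back at 15. Copper-catalysed α-selective protoboration of the propargylic silyl ether 12 (CuCl 5 mol%, 1,3-dimesitylimidazolinium chloride, NaOt-Bu, B2pin2, MeOH, THF) gives (S)-triethyl{[6-methyl-2-(4,4,5,5-tetramethyl-1,3,2-dioxaborolan-2-yl)hepta-1,5-dien-3-yl]oxy}silane F1. Rhodium-catalysed Hayashi–Miyaura 1,4-addition of F1 to 5 ([Rh(OH)((S)-binap)]2 or its antipode, whichever adds anti to the oxirane; dioxane/H2O, 40 °C, no added base) gives (1S,4S,6S)-1-methyl-4-[(3S)-6-methyl-3-(triethylsilyloxy)hepta-1,5-dien-2-yl]-7-oxabicyclo[4.1.0]heptan-2-one F2. Soft enolisation (Et3SiOTf, Et3N, CH2Cl2, 0 °C; only C3 can enolise) returns 15.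

Step 11, the Rubottom oxidation. The dioxirane may also attack the trisubstituted side-chain alkene. The fallback sets out from 15 and comes back at 17, and replaces electrophilic epoxidation by enolate hydroxylation. HF·pyridine/pyridine in THF removes both silyl groups of 15 to give (1S,4S,6S)-4-[(3S)-3-hydroxy-6-methylhepta-1,5-dien-2-yl]-1-methyl-7-oxabicyclo[4.1.0]heptan-2-one F3. Its potassium alkoxide–enolate (KN(SiMe3)2, 2.2 equiv, THF, −78 °C) is hydroxylated with 2-(phenylsulfonyl)-3-phenyloxaziridine (Davis oxidation), which does not epoxidise alkenes, anti to the C4 substituent to give 17.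

Step 13, the triple angeloylation. Three hindered secondary alcohols must be acylated with a hindered acid that isomerises easily to the (E)-tiglate. The fallback sets out from 18 and comes back at 19, and builds the (Z)-alkenes in place instead of transferring them. All three hydroxyls are esterified with 2-[bis(2,2,2-trifluoroethoxy)phosphoryl]propanoic acid (N,N'-dicyclohexylcarbodiimide, DMAP, CH2Cl2) to the tris-phosphonate triester F4. Threefold Still–Gennari olefination with acetaldehyde (KN(SiMe3)2, 18-crown-6, THF, −78 °C) then gives 19.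

Further compounds
F1 | step 10 | (S)-triethyl{[6-methyl-2-(4,4,5,5-tetramethyl-1,3,2-dioxaborolan-2-yl)hepta-1,5-dien-3-yl]oxy}silane | C=C(B1OC(C)(C)C(C)(C)O1)[C@H](CC=C(C)C)O[Si](CC)(CC)CC
F2 | step 10 | (1S,4S,6S)-1-methyl-4-[(3S)-6-methyl-3-(triethylsilyloxy)hepta-1,5-dien-2-yl]-7-oxabicyclo[4.1.0]heptan-2-one | C=C([C@H](CC=C(C)C)O[Si](CC)(CC)CC)[C@H]1C[C@@H]2O[C@]2(C)C(=O)C1
F3 | step 11 | (1S,4S,6S)-4-[(3S)-3-hydroxy-6-methylhepta-1,5-dien-2-yl]-1-methyl-7-oxabicyclo[4.1.0]heptan-2-one | C=C([C@H](CC=C(C)C)O)[C@H]1C[C@@H]2O[C@]2(C)C(=O)C1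
F4 | step 13 | (1S,2S,3R,4R,6S)-1-methyl-4-[(3S)-3-({2-[bis(2,2,2-trifluoroethoxy)phosphoryl]propanoyl}oxy)-6-methylhepta-1,5-dien-2-yl]-7-oxabicyclo[4.1.0]heptane-2,3-diyl bis{2-[bis(2,2,2-trifluoroethoxy)phosphoryl]propanoate} (epimer mixture at the phosphonate-bearing carbons) | C=C([C@H](CC=C(C)C)OC(=O)C(C)P(=O)(OCC(F)(F)F)OCC(F)(F)F)[C@H]1C[C@@H]2O[C@]2(C)[C@@H](OC(=O)C(C)P(=O)(OCC(F)(F)F)OCC(F)(F)F)[C@@H]1OC(=O)C(C)P(=O)(OCC(F)(F)F)OCC(F)(F)F
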